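**Plan**

- Retrosynthesis: the O6–acyl bond is cut first, then C8–C12 (formyl carbon from CO on a C7=C8 enol triflate), then C6–O (conjugate borylation of a Δ6-8-ketone), and last C9–C10, which opens ring B to an acyclic 2,3-dioxo ester hung on ring A.
- Enabling feature: C9 is a fully substituted carbinol carbon that carries the C11 carboxyl, is bonded to quaternary C10 and sits next to C8. This is the pattern left when the C5=C10 alkene of ring A adds through C10 to the central carbonyl of a 2,3-dioxo ester and gives up H6.
- Forward: ring A is bought (dihydro-β-ionone), the chain is extended by C11 and oxidised to the tricarbonyl, ring B closes at C9–C10 in the copper–bisoxazoline carbonyl-ene step, then 5-H, 6-O, C12, the acyl group and the free acid follow.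
- Stereochemistry: C9 from the chiral ligand; C10 relative to C9 through the cyclic transition state; C5 by α-face protonation in the enone isomerization; C6 (6α, 6S) by α-face borylation opposite the axial C10 and C4 methyl groups; the all-E triene is bought.

Key step: step 4

Remark: drimane numbering is used (C11 on C9, C12 on C8, C15 on C10; α is the face opposite C15). The target is taken as the open 12-oxo-11-oic acid as drawn, although its cyclic hydroxy-lactone tautomer may be present at equilibrium.

**Route**

Step 1
Reactants: 1 dihydro-β-ionone, 4-(2,6,6-trimethylcyclohex-1-en-1-yl)butan-2-one; 2 dimethyl carbonate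
Product: 3 methyl 3-oxo-5-(2,6,6-trimethylcyclohex-1-en-1-yl)pentanoate
Conditions: NaH (2.5 equiv), dimethyl carbonate (3 equiv), THF, reflux; aq HCl quench
Reagents that add atoms: dimethyl carbonate (2), COC(=O)OC
Why: Claisen-type C-acylation of the methyl-side enolate of a methyl ketone by a dialkyl carbonate, driven by irreversible deprotonation of the β-keto ester formed; no stereocentre arises.

Step 2
Reactants: 3 methyl 3-oxo-5-(2,6,6-trimethylcyclohex-1-en-1-yl)pentanoate; 4 4-methoxybenzyl alcohol
Product: 5 4-methoxybenzyl 3-oxo-5-(2,6,6-trimethylcyclohex-1-en-1-yl)pentanoate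
Conditions: DMAP (0.3 equiv), toluene, reflux, 4 Å MS (Soxhlet) to remove MeOH
Reagents that add atoms: 4-methoxybenzyl alcohol (4), COc1ccc(CO)cc1
Why: DMAP-catalysed transesterification of a β-keto ester under neutral conditions installs an ester that mild acid can remove at the end without a nucleophile at the hindered C11 carbonyl, so the trienoate will survive.

Step 3
Reactants: 5 4-methoxybenzyl 3-oxo-5-(2,6,6-trimethylcyclohex-1-en-1-yl)pentanoate
Product: 7 4-methoxybenzyl 2,3-dioxo-5-(2,6,6-trimethylcyclohex-1-en-1-yl)pentanoate, via tricarbonyl hydrate 6 (not isolated)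
Conditions: Dess–Martin periodinane (2.5 equiv), pyridine, wet CH2Cl2, 0 °C to rt; aq NaHCO3 wash; then toluene azeotrope (≤40 °C, reduced pressure) and 4 Å MS, CH2Cl2; solution used at once
Reagents that add atoms: Dess–Martin periodinane, CC(=O)OI1(OC(C)=O)(OC(C)=O)OC(=O)c2ccccc12; water, O (between them the source of the new C2 oxygen)
Why: Oxidation of the activated methylene of a β-keto ester to the vicinal tricarbonyl by Dess–Martin periodinane and pyridine is an established entry to 2,3-dioxo esters that, unlike dioxirane, ozone or singlet-oxygen routes, leaves the tetrasubstituted alkene alone, and low-temperature azeotropic drying of the hydrate frees the central carbonyl without heating the ene-prone substrate; no stereocentre is formed.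

Step 4
Reactants: 7 4-methoxybenzyl 2,3-dioxo-5-(2,6,6-trimethylcyclohex-1-en-1-yl)pentanoate
Product: 8 4-methoxybenzyl (9S,10S)-9-hydroxy-8-oxo-12-nordrim-5-en-11-oate
Conditions: Cu(OTf)2 (10 mol %), tBu-box [2,2'-(propane-2,2-diyl)bis(4-tert-butyl-4,5-dihydrooxazole)] (11 mol %, one enantiomer), 4 Å MS, CH2Cl2, slow addition of 7, −40 °C to 0 °C
Reagents that add atoms: none
Why: Proposed new method: the divalent copper–bisoxazoline cation should chelate the C9 and ester carbonyls of 7 as it does those of α-keto esters, and the C5=C10 alkene then adds through C10 to the activated C9 while H6 passes to the carbonyl oxygen, either in one asynchronous ene step or by Prins addition to a C5 cation that loses H6, leaving C5=C6. The closest known reactions are the Cu(OTf)2–bisoxazoline carbonyl-ene cyclizations of unsaturated α-keto esters and the intermolecular copper–bisoxazoline ene reactions of 2,3-dioxo esters at the central carbonyl; new here is the intramolecular case with a tetrasubstituted alkene whose allylic hydrogen lies inside the tether. Ring B closes in a six-membered mode that is endo with respect to C5=C10 and exo with respect to the C9 carbonyl. C9 is set by the ligand, whose tert-butyl group covers one face of the chelated carbonyl so that C10 bonds to the Re face (the ligand is used as the enantiomer that delivers the drawn configuration of 8; both enantiomers are equally available). C10 follows from C9 because both the transfer of H6 to the copper-bound oxygen and the opposition of the C8 and C9 carbonyl dipoles require that oxygen to sit pseudo-axial and anti to the C10 methyl, which places the hydroxyl trans to C15. The step needs C10 rather than C5 to bond and the alkene to end at C5=C6: attack by C5 would demand a five-membered spiro closure at the carbon shielded by the C4 gem-dimethyl group, and C6 carries the only hydrogens next to C5.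

Step 5
Reactants: 8 4-methoxybenzyl (9S,10S)-9-hydroxy-8-oxo-12-nordrim-5-en-11-oate
Product: 9 4-methoxybenzyl 9α-hydroxy-8-oxo-12-nor-5α-drim-6-en-11-oate
Conditions: DBU (0.3 equiv), toluene, rt
Reagents that add atoms: none
Why: Base-mediated isomerization of a β,γ- to an α,β-unsaturated ketone through the extended dienolate is driven by conjugation and by relief of the allylic strain between H6 and the C4 methyl groups, and C5 should be protonated on the α face because the β face is covered by the axial C10 and C4 methyl groups, giving the trans ring fusion (5α-H).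

Step 6
Reactants: 9 4-methoxybenzyl 9α-hydroxy-8-oxo-12-nor-5α-drim-6-en-11-oate
Product: 11 4-methoxybenzyl 6α,9α-dihydroxy-8-oxo-12-nor-5α-driman-11-oate, via C6 pinacol boronate 10 (not isolated)
Conditions: CuCl (5 mol %), NaOtBu (10 mol %), DPEphos (5 mol %), B2pin2 (1.2 equiv), MeOH (2 equiv), THF, rt; then NaBO3·4H2O, THF/H2O, rt
Reagents that add atoms: sodium perborate, [Na+].[O-]B1OO1 (oxygen at C6); bis(pinacolato)diboron, CC1(C)OB(OC1(C)C)B1OC(C)(C)C(C)(C)O1 (boron of intermediate 10 only)
Why: Copper-catalysed conjugate borylation of an enone followed by oxidation of the C–B bond with retention; the boryl–copper species should add to C6 from the α face, opposite the axial β methyl groups at C10 and C4, which sets 6α-OH.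

Step 7
Reactants: 11 4-methoxybenzyl 6α,9α-dihydroxy-8-oxo-12-nor-5α-driman-11-oate
Product: 12 4-methoxybenzyl 9α-hydroxy-8-oxo-6α-(triethylsilyloxy)-12-nor-5α-driman-11-oate
Conditions: Et3SiCl (1.3 equiv), imidazole (2.5 equiv), DMF, 0 °C to rt
Reagents that add atoms: chlorotriethylsilane, CC[Si](Cl)(CC)CC
Why: Silylation of a secondary alcohol with a silyl chloride and imidazole; the tertiary C9 hydroxyl, flanked by quaternary C10 and two carbonyl groups, reacts far more slowly and stays free.

Step 8
Reactants: 12 4-methoxybenzyl 9α-hydroxy-8-oxo-6α-(triethylsilyloxy)-12-nor-5α-driman-11-oate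
Product: 13 4-methoxybenzyl 9α-hydroxy-6α-(triethylsilyloxy)-8-(trifluoromethylsulfonyloxy)-12-nor-5α-drim-7-en-11-oate
Conditions: KN(SiMe3)2 (2.2 equiv), THF, −78 °C; Comins' reagent (1.2 equiv), −78 °C; aq NH4Cl
Reagents that add atoms: Comins' reagent, N-(5-chloropyridin-2-yl)-1,1,1-trifluoro-N-(trifluoromethylsulfonyl)methanesulfonamide, FC(F)(F)S(=O)(=O)N(c1ccc(Cl)cn1)S(=O)(=O)C(F)(F)F
Why: Kinetic enolate O-triflation with Comins' reagent: C7 carries the only enolisable hydrogens (C9 is quaternary), the first equivalent of base is taken up by the C9 hydroxyl whose hindered alkoxide should not be sulfonylated, and at −78 °C the β-silyloxy enolate should not eliminate.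

Step 9
Reactants: 13 4-methoxybenzyl 9α-hydroxy-6α-(triethylsilyloxy)-8-(trifluoromethylsulfonyloxy)-12-nor-5α-drim-7-en-11-oate
Product: 15 4-methoxybenzyl 6α,9α-dihydroxy-12-oxo-5α-drim-7-en-11-oate, via silyl ether enal 14 (not isolated)
Conditions: Pd(OAc)2 (5 mol %), 1,3-bis(diphenylphosphino)propane (5 mol %), CO (1 atm), Et3SiH (2 equiv), Et3N, DMF, 70 °C; then HF·pyridine, pyridine, THF, 0 °C
Reagents that add atoms: carbon monoxide, [C-]#[O+]
Why: Palladium-catalysed reductive carbonylation (formylation) of an enol triflate, by oxidative addition to zerovalent palladium, CO insertion and hydride transfer from the silane to the acylpalladium, gives the enal, and buffered HF·pyridine then cleaves the C6 silyl ether (and any silyl ether formed at O9 by the silyl triflate co-product) without touching the 4-methoxybenzyl ester.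

Step 10
Reactants: 15 4-methoxybenzyl 6α,9α-dihydroxy-12-oxo-5α-drim-7-en-11-oate; 16 (2E,4E,6E)-octa-2,4,6-trienoic acid
Product: 17 4-methoxybenzyl 9α-hydroxy-6α-[(2E,4E,6E)-octa-2,4,6-trienoyloxy]-12-oxo-5α-drim-7-en-11-oate
Conditions: 16 (1.5 equiv), 2,4,6-trichlorobenzoyl chloride, Et3N, THF, rt; then 15, DMAP, toluene, rt
Reagents that add atoms: (2E,4E,6E)-octa-2,4,6-trienoic acid (16), C/C=C/C=C/C=C/C(=O)O
Why: Yamaguchi esterification through the mixed 2,4,6-trichlorobenzoic anhydride acylates the hindered secondary 6α-hydroxyl with retention at C6, while the tertiary C9 hydroxyl does not react and the triene keeps its all-E geometry.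

Step 11
Reactants: 17 4-methoxybenzyl 9α-hydroxy-6α-[(2E,4E,6E)-octa-2,4,6-trienoyloxy]-12-oxo-5α-drim-7-en-11-oate
Product: 18 (5S,6S,9S,10S)-9-hydroxy-6-[(2E,4E,6E)-octa-2,4,6-trienoyloxy]-12-oxodrim-7-en-11-oic acid
Conditions: CF3CO2H/CH2Cl2 (1:9), anisole (5 equiv), 0 °C
Reagents that add atoms: none
Why: Acidolysis of a 4-methoxybenzyl ester by alkyl–oxygen cleavage to the stabilised benzylic cation (trapped by anisole) needs no nucleophile at the hindered C11 carbonyl and so should spare the trienoate, the enal and the tertiary allylic alcohol, whose ionisation is disfavoured by the adjacent carboxyl and the electron-poor alkene.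

**Compound list**

1 | dihydro-β-ionone, 4-(2,6,6-trimethylcyclohex-1-en-1-yl)butan-2-one | CC(=O)CCC1=C(C)CCCC1(C)C | starting material
2 | dimethyl carbonate | COC(=O)OC | starting material
3 | methyl 3-oxo-5-(2,6,6-trimethylcyclohex-1-en-1-yl)pentanoate | COC(=O)CC(=O)CCC1=C(C)CCCC1(C)C | intermediate
4 | 4-methoxybenzyl alcohol | COc1ccc(CO)cc1 | starting material
5 | 4-methoxybenzyl 3-oxo-5-(2,6,6-trimethylcyclohex-1-en-1-yl)pentanoate | COc1ccc(COC(=O)CC(=O)CCC2=C(C)CCCC2(C)C)cc1 | intermediate
6 | 4-methoxybenzyl 2,2-dihydroxy-3-oxo-5-(2,6,6-trimethylcyclohex-1-en-1-yl)pentanoate (tricarbonyl hydrate, not isolated) | COc1ccc(COC(=O)C(O)(O)C(=O)CCC2=C(C)CCCC2(C)C)cc1 | intermediate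
7 | 4-methoxybenzyl 2,3-dioxo-5-(2,6,6-trimethylcyclohex-1-en-1-yl)pentanoate | COc1ccc(COC(=O)C(=O)C(=O)CCC2=C(C)CCCC2(C)C)cc1 | intermediate
8 | 4-methoxybenzyl (9S,10S)-9-hydroxy-8-oxo-12-nordrim-5-en-11-oate, i.e. (1S,8aS)-1-hydroxy-5,5,8a-trimethyl-2-oxo-1,2,3,5,6,7,8,8a-octahydronaphthalene-1-carboxylate (9α-OH, 10β-CH3) | COc1ccc(COC(=O)[C@@]2(O)C(=O)CC=C3C(C)(C)CCC[C@]23C)cc1 | intermediate
9 | 4-methoxybenzyl 9α-hydroxy-8-oxo-12-nor-5α-drim-6-en-11-oate | COc1ccc(COC(=O)[C@@]2(O)C(=O)C=C[C@H]3C(C)(C)CCC[C@]23C)cc1 | intermediate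
10 | 4-methoxybenzyl 9α-hydroxy-8-oxo-6α-(4,4,5,5-tetramethyl-1,3,2-dioxaborolan-2-yl)-12-nor-5α-driman-11-oate (not isolated) | COc1ccc(COC(=O)[C@@]2(O)C(=O)C[C@H](B4OC(C)(C)C(C)(C)O4)[C@H]3C(C)(C)CCC[C@]23C)cc1 | intermediate
11 | 4-methoxybenzyl 6α,9α-dihydroxy-8-oxo-12-nor-5α-driman-11-oate | COc1ccc(COC(=O)[C@@]2(O)C(=O)C[C@H](O)[C@H]3C(C)(C)CCC[C@]23C)cc1 | intermediate
12 | 4-methoxybenzyl 9α-hydroxy-8-oxo-6α-(triethylsilyloxy)-12-nor-5α-driman-11-oate | COc1ccc(COC(=O)[C@@]2(O)C(=O)C[C@H](O[Si](CC)(CC)CC)[C@H]3C(C)(C)CCC[C@]23C)cc1 | intermediate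
13 | 4-methoxybenzyl 9α-hydroxy-6α-(triethylsilyloxy)-8-(trifluoromethylsulfonyloxy)-12-nor-5α-drim-7-en-11-oate | COc1ccc(COC(=O)[C@@]2(O)C(OS(=O)(=O)C(F)(F)F)=C[C@H](O[Si](CC)(CC)CC)[C@H]3C(C)(C)CCC[C@]23C)cc1 | intermediate
14 | 4-methoxybenzyl 9α-hydroxy-12-oxo-6α-(triethylsilyloxy)-5α-drim-7-en-11-oate (not isolated) | COc1ccc(COC(=O)[C@@]2(O)C(C=O)=C[C@H](O[Si](CC)(CC)CC)[C@H]3C(C)(C)CCC[C@]23C)cc1 | intermediate
15 | 4-methoxybenzyl 6α,9α-dihydroxy-12-oxo-5α-drim-7-en-11-oate | COc1ccc(COC(=O)[C@@]2(O)C(C=O)=C[C@H](O)[C@H]3C(C)(C)CCC[C@]23C)cc1 | intermediate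
16 | (2E,4E,6E)-octa-2,4,6-trienoic acid | C/C=C/C=C/C=C/C(=O)O | starting material
17 | 4-methoxybenzyl 9α-hydroxy-6α-[(2E,4E,6E)-octa-2,4,6-trienoyloxy]-12-oxo-5α-drim-7-en-11-oate | COc1ccc(COC(=O)[C@@]2(O)C(C=O)=C[C@H](OC(=O)/C=C/C=C/C=C/C)[C@H]3C(C)(C)CCC[C@]23C)cc1 | intermediate
18 | (5S,6S,9S,10S)-9-hydroxy-6-[(2E,4E,6E)-octa-2,4,6-trienoyloxy]-12-oxodrim-7-en-11-oic acid, i.e. (1S,4S,4aS,8aS)-2-formyl-1-hydroxy-5,5,8a-trimethyl-4-[(2E,4E,6E)-octa-2,4,6-trienoyloxy]-1,4,4a,5,6,7,8,8a-octahydronaphthalene-1-carboxylic acid | C/C=C/C=C/C=C/C(=O)O[C@H]1C=C(C=O)[C@](O)(C(=O)O)[C@@]2(C)CCCC(C)(C)[C@H]12 | target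

**Step count and risks**

Total step count: 11. Longest linear sequence: 11 steps (1 to 18); compounds 2, 4 and 16 enter as purchased reagents.

Steps most likely to fail:

1. Step 4 (the proposed new method). What may go wrong: weak facial discrimination at the chelated C9 carbonyl, pairing of the wrong C9 and C10 faces (hydroxyl cis to the methyl), non-catalysed background cyclization, or diversion of the developing C5 cation into spiro closure or methyl migration. The fallback uses known chemistry, sets out from 3 and returns at 9. SnCl4 in CH2Cl2 should cyclize 3 by the established cation–olefin route (protonation at C5, attack of the enol carbon C9 on C10) to racemic trans-fused methyl 8-oxo-12-nor-5α-driman-11-oate F1. DMAP-catalysed transesterification with 4 would give the 4-methoxybenzyl ester F2. Enolate hydroxylation (KN(SiMe3)2, then 2-(phenylsulfonyl)-3-phenyloxaziridine) on the α face, opposite the C10 methyl, would give the racemic 9α-hydroxy keto ester F3. IBX dehydrogenation towards C7, the only enolisable position, would give the racemic form of the enone F4, and preparative chromatography on a chiral stationary phase would deliver 9. The same C9–C10 bond is made, but with reversed polarity and without catalyst control.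

2. Step 3. What may go wrong: oxidative C–C cleavage of the tricarbonyl by excess periodinane, or cyclization of the free tricarbonyl during drying, before the chiral catalyst is present. The fallback sets out from 5 and returns at 6. Ehrlich–Sachs condensation of 5 with N,N-dimethyl-4-nitrosoaniline (cat. K2CO3, EtOH) would give the 2-arylimino-3-oxo ester F5, and hydrolysis with cold dilute aqueous H2SO4 under ether would give the hydrate 6 with no oxidant involved. 6 is then dried as in step 3, or over 4 Å MS with the copper catalyst already present.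

3. Step 9. What may go wrong: hydride capture of the vinylpalladium intermediate before CO insertion (reduction to the C8–H alkene), or slow carbonylation next to the quaternary C9. The fallback sets out from 13 and returns at 14. Stille coupling of 13 with (tributylstannyl)methanol (Pd(PPh3)4, LiCl, dioxane, 100 °C) would give the C12 allylic alcohol F6, and MnO2 in CH2Cl2 would oxidise it to 14, which is desilylated as in the second half of step 9.

**Further compounds**

F1 | step 4 | methyl (±)-8-oxo-12-nor-5α-driman-11-oate (racemate, one enantiomer drawn) | COC(=O)[C@H]1C(=O)CC[C@H]2C(C)(C)CCC[C@]12C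
F2 | step 4 | 4-methoxybenzyl (±)-8-oxo-12-nor-5α-driman-11-oate (racemate, one enantiomer drawn) | COc1ccc(COC(=O)[C@H]2C(=O)CC[C@H]3C(C)(C)CCC[C@]23C)cc1
F3 | step 4 | 4-methoxybenzyl (±)-9α-hydroxy-8-oxo-12-nor-5α-driman-11-oate (racemate, one enantiomer drawn) | COc1ccc(COC(=O)[C@@]2(O)C(=O)CC[C@H]3C(C)(C)CCC[C@]23C)cc1
F4 | step 4 | 4-methoxybenzyl (±)-9α-hydroxy-8-oxo-12-nor-5α-drim-6-en-11-oate (racemic form of 9, one enantiomer drawn) | COc1ccc(COC(=O)[C@@]2(O)C(=O)C=C[C@H]3C(C)(C)CCC[C@]23C)cc1
F5 | step 3 | 4-methoxybenzyl 2-{[4-(dimethylamino)phenyl]imino}-3-oxo-5-(2,6,6-trimethylcyclohex-1-en-1-yl)pentanoate | COc1ccc(COC(=O)C(=Nc2ccc(N(C)C)cc2)C(=O)CCC3=C(C)CCCC3(C)C)cc1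
F6 | step 9 | 4-methoxybenzyl 9α,12-dihydroxy-6α-(triethylsilyloxy)-5α-drim-7-en-11-oate | COc1ccc(COC(=O)[C@@]2(O)C(CO)=C[C@H](O[Si](CC)(CC)CC)[C@H]3C(C)(C)CCC[C@]23C)cc1
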